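**Retrosynthetic overview**
- The strategy rests on the ester carbonyl carbon, which sits between C1 of the catechol benzene ring and the O1 oxygen of the anteiso C19 chain. Both bonds to this carbon are cut at once, giving a 3-halocatechol, carbon monoxide and (S)-16-methyloctadecan-1-ol.
- The catechol is carried as its bis(benzyl) ether, made from 3-bromocatechol, and is unmasked last by hydrogenolysis.
- The chiral alcohol is cut at C14–C15: (S)-2-methylbutylmagnesium bromide (chiral pool, fixes C16) plus THP-protected 14-bromotetradecan-1-ol, joined by copper-catalysed coupling.
- No ring is formed at any stage; the only ring, the benzene ring, is bought in 3-bromocatechol.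

Key step: step 5

Remark on the chemistry: the tetrahydropyranyl ethers 5 and 8 (and F5 of a fallback) are taken as mixtures of both configurations at the acetal carbon, which is written without a descriptor and is removed in step 4.

**Route**

Step 1
Reactants: 1 3-bromobenzene-1,2-diol; 2 benzyl bromide (2.3 equiv)
Product: 3 1,2-bis(benzyloxy)-3-bromobenzene
Conditions: K2CO3 (3 equiv), DMF, 60 °C, N2
Reagents that add atoms: none
Why: Williamson ether synthesis, in which both phenoxide oxygens displace bromide from the benzylic halide while the aryl bromide is inert and the inert atmosphere protects the catechol from oxidation.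

Step 2
Reactants: 4 14-bromotetradecan-1-ol
Product: 5 2-[(14-bromotetradecyl)oxy]tetrahydro-2H-pyran
Conditions: 3,4-dihydro-2H-pyran (1.5 equiv), PPTS (cat.), CH2Cl2, rt
Reagents that add atoms: 3,4-dihydro-2H-pyran, C1=COCCC1
Why: acid-catalysed addition of the alcohol to the enol ether (tetrahydropyranylation) masks the hydroxyl so that it cannot quench the Grignard reagent of step 3.

Step 3
Reactants: 6 (S)-1-bromo-2-methylbutane (1.5 equiv); 5 2-[(14-bromotetradecyl)oxy]tetrahydro-2H-pyran
Product: 8 2-{[(16S)-16-methyloctadecyl]oxy}tetrahydro-2H-pyran, via (S)-2-methylbutylmagnesium bromide 7 (not isolated)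
Conditions: 6, Mg, THF, 50 °C; then 5, Li2CuCl4 (3 mol%), THF, −10 °C to rt
Reagents that add atoms: none
Why: Kochi-type copper-catalysed sp3–sp3 cross-coupling of a primary alkyl Grignard reagent with a primary alkyl bromide forms C14–C15, and the stereocentre, which comes from the chiral pool and lies beta to the carbon–magnesium bond, is not touched and keeps the S descriptor because the long chain outranks ethyl just as CH2Br did.

Step 4
Reactants: 8 2-{[(16S)-16-methyloctadecyl]oxy}tetrahydro-2H-pyran
Product: 9 (S)-16-methyloctadecan-1-ol
Conditions: TsOH·H2O (cat.), MeOH/THF, rt
Reagents that add atoms: none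
Why: acid-catalysed transacetalisation to methanol cleaves the THP acetal, and nothing else in the saturated chain is acid-sensitive.

Step 5
Reactants: 3 1,2-bis(benzyloxy)-3-bromobenzene (1.3 equiv); 9 (S)-16-methyloctadecan-1-ol; 10 carbon monoxide
Product: 11 (S)-16-methyloctadecyl 2,3-bis(benzyloxy)benzoate
Conditions: Pd(OAc)2 (5 mol%), Xantphos (6 mol%), Et3N (3 equiv), CO (1 atm, balloon), toluene, 90 °C
Reagents that add atoms: none
Why: Pd(OAc)2 is reduced in the flask to a zerovalent palladium–Xantphos complex that inserts into the aryl C–Br bond of 3, CO then coordinates and undergoes migratory insertion to give an aroyl complex of divalent palladium, and attack of the primary alcohol 9 assisted by Et3N releases ester 11 and returns zerovalent palladium. The closest known reaction type is the Heck-type alkoxycarbonylation of aryl bromides at atmospheric CO pressure with wide-bite-angle diphosphine ligands. Two bonds form at the new carbonyl carbon (aryl C1–C(=O) and C(=O)–O), no ring is closed and no stereocentre is created, and the C16 centre of 9 lies fifteen carbons from the reacting oxygen and cannot be affected. The step needs chemoselectivity for single CO insertion and O-acylation over direct aryl ether formation, double carbonylation to the alpha-keto ester, and hydrodebromination through beta-hydride elimination from a palladium alkoxide. This should be secured by the wide bite angle of Xantphos, the low CO pressure and the unhindered primary hydroxyl of 9 that traps the aroyl complex quickly, while the ortho benzyloxy group is a tolerated ether and the inexpensive bromide 3 is used in slight excess so that the chiral alcohol is consumed completely.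

Step 6
Reactants: 11 (S)-16-methyloctadecyl 2,3-bis(benzyloxy)benzoate
Product: 12 gentiside F, (S)-16-methyloctadecyl 2,3-dihydroxybenzoate
Conditions: H2 (1 atm), Pd/C (10% palladium on carbon), EtOAc, rt
Reagents that add atoms: none
Why: catalytic hydrogenolysis cleaves both benzylic C–O bonds of the aryl benzyl ethers, while the alkyl benzoate, the saturated chain and the remote stereocentre are inert under these neutral conditions.

**Compound list**
1 | 3-bromobenzene-1,2-diol | Oc1cccc(Br)c1O | starting material
2 | benzyl bromide | BrCc1ccccc1 | starting material
3 | 1,2-bis(benzyloxy)-3-bromobenzene | Brc1cccc(OCc2ccccc2)c1OCc1ccccc1 | intermediate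
4 | 14-bromotetradecan-1-ol | OCCCCCCCCCCCCCCBr | starting material
5 | 2-[(14-bromotetradecyl)oxy]tetrahydro-2H-pyran (both configurations at the acetal carbon) | BrCCCCCCCCCCCCCCOC1CCCCO1 | intermediate
6 | (S)-1-bromo-2-methylbutane | CC[C@H](C)CBr | starting material
7 | (S)-2-methylbutylmagnesium bromide | CC[C@H](C)C[Mg]Br | intermediate
8 | 2-{[(16S)-16-methyloctadecyl]oxy}tetrahydro-2H-pyran (both configurations at the acetal carbon) | CC[C@H](C)CCCCCCCCCCCCCCCOC1CCCCO1 | intermediate
9 | (S)-16-methyloctadecan-1-ol | CC[C@H](C)CCCCCCCCCCCCCCCO | intermediate
10 | carbon monoxide | [C-]#[O+] | starting material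
11 | (S)-16-methyloctadecyl 2,3-bis(benzyloxy)benzoate | CC[C@H](C)CCCCCCCCCCCCCCCOC(=O)c1cccc(OCc2ccccc2)c1OCc1ccccc1 | intermediate
12 | gentiside F, (S)-16-methyloctadecyl 2,3-dihydroxybenzoate | CC[C@H](C)CCCCCCCCCCCCCCCOC(=O)c1cccc(O)c1O | target

**Step count**
Total steps: 6. Longest linear sequence: 5 steps (steps 2, 3, 4, 5, 6, from 14-bromotetradecan-1-ol); step 1 is a one-step side branch that joins at step 5.

**Steps most likely to fail**

1. Step 5. Oxidative addition into the electron-rich C–Br bond flanked by an ortho alkoxy group may be slow. A palladium alkoxide of 9 may then undergo beta-hydride elimination, which reduces the aryl bromide and wastes the chiral alcohol, and the catalyst may be deactivated under CO. The fallback forms the two bonds in separate operations and sets out from 3. Bromine–lithium exchange with n-BuLi in THF at −78 °C should give 2,3-bis(benzyloxy)phenyllithium F1. Quenching with CO2 and work-up with aqueous HCl should give 2,3-bis(benzyloxy)benzoic acid F2. Steglich esterification of this acid with 9 (DCC, DMAP cat., CH2Cl2, rt) comes back to the route at 11.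

2. Step 3. Formation of the beta-branched Grignard reagent may be sluggish and accompanied by Wurtz-type homocoupling, and the coupling may stall, leaving bromide 5 unconverted or reduced. The fallback replaces the organomagnesium nucleophile by a sulfone-stabilised carbanion and sets out from 6. Displacement with PhSO2Na (NaI cat., DMF, 80 °C) should give {[(2S)-2-methylbutyl]sulfonyl}benzene F3. Deprotonation with n-BuLi in THF at −78 °C should give {[(2S)-1-lithio-2-methylbutyl]sulfonyl}benzene F4. Alkylation with 5 (DMPU, −78 °C to rt) should give 2-{[(16S)-16-methyl-15-(phenylsulfonyl)octadecyl]oxy}tetrahydro-2H-pyran F5, as a mixture at C15. Reductive desulfonylation with Na(Hg) in MeOH/THF removes that centre and comes back to the route at 8. The C16 centre is not acidic and is not touched.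

3. Step 6. Cleavage of the second benzyl ether may stop short because the waxy substrate dissolves poorly or because phosphine and palladium residues from step 5 poison the catalyst, and the free catechol may oxidise in air during work-up. The fallback removes the benzyl groups by Lewis acid instead of hydrogen and sets out from 11. BCl3 with pentamethylbenzene as benzyl cation scavenger in CH2Cl2 at −78 °C, followed by aqueous work-up, should give 12 directly, with the alkyl ester left intact; it makes no new compound (F0).

**Further compounds**
F1 | step 5 | 2,3-bis(benzyloxy)phenyllithium | [Li]c1cccc(OCc2ccccc2)c1OCc1ccccc1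
F2 | step 5 | 2,3-bis(benzyloxy)benzoic acid | OC(=O)c1cccc(OCc2ccccc2)c1OCc1ccccc1
F3 | step 3 | {[(2S)-2-methylbutyl]sulfonyl}benzene | CC[C@H](C)CS(=O)(=O)c1ccccc1
F4 | step 3 | {[(2S)-1-lithio-2-methylbutyl]sulfonyl}benzene | CC[C@H](C)C([Li])S(=O)(=O)c1ccccc1
F5 | step 3 | 2-{[(16S)-16-methyl-15-(phenylsulfonyl)octadecyl]oxy}tetrahydro-2H-pyran | CC[C@H](C)C(CCCCCCCCCCCCCCOC1CCCCO1)S(=O)(=O)c1ccccc1
F0 | step 6 | none | none
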